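## Analysis of the target

The target is a flavonol: ring A is fused to the 3-hydroxy-4-pyranone ring C, and ring B sits on C2. Ring A carries methoxy groups on C5 and C6, a free hydroxyl on C7, hydrogen on C8, the ring oxygen on C8a and the carbonyl-bearing carbon C4a. Ring B has a 4'-methoxy group and, on C3', a (2R)-2-hydroxy-3-methylbut-3-enyl chain (from the SMILES: OH > isopropenyl > CH2Ar > H, R). This secondary allylic carbinol is the only stereocentre. It is insulated from the core by a CH2 group and an arene, so it has to be set by a reagent. The sensitive groups are the allylic alcohol beside a 1,1-disubstituted alkene (acid, hydrogenation and electrophilic oxidants are excluded), the chelating 3-hydroxy-4-pyranone, and the C5 methyl ether peri to the carbonyl. The synthesis is hard for three reasons: the 5,6-di-O-methyl/7-hydroxy pattern cannot be made reliably by selective methylation of a triol; C4a and C8 are both flanked by two oxygens, so carbon must be placed on C4a only; and a C5 substituent tends to divert oxidative flavonol closure towards aurones. The strategy rests on the arrangement O7–C8(H)–O8a next to the methoxy carbons C5 and C6. A vinylketene (C7, C4a, C5, C6) and an oxygenated alkyne (C8, C8a) assemble exactly this pattern, with the methyl ethers already in place.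

## Retrosynthetic reasoning

**35 to 34 (O7–allyl bond).** O7 must be masked during the basic, oxidative assembly of ring C. An allyl ether is chosen because it withstands hydroxide and peroxide and is removed by a zerovalent palladium catalyst under neutral conditions. A silyl ether para to the carbonyl would not survive hydroxide, and an acetal would need acid in the presence of the allylic alcohol.

**34 to 33 (O1–C2 and C3–O bonds).** Ring C is opened to the 2'-hydroxychalcone 33. The forward Algar–Flynn–Oyamada reaction closes the pyranone and installs the 3-hydroxyl in one operation at the correct oxidation level.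

**33 to 24 and 32 (C2=C3 bond).** Cutting the enone gives the ring A methyl ketone 24 and the ring B aldehyde 32. This is the convergent point: the stereocentre arrives in 32, and the forward Claisen–Schmidt condensation needs only hydroxide.

**32 back to 25 (formyl C–C bond, carbinol C–H bond, acyl–alkenyl bond).** The aldehyde comes from the aryl bromide 30 by halogen–metal exchange. The carbinol comes from enantioselective reduction of enone 29. The enone comes from Weinreb amide 27 and the Grignard reagent 28, and 27 from the commercial acid 25. The stereocentre is set early on a small molecule, where a resolution remains affordable.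

**24 back to 16 (C4a–acetyl bond).** The acetyl group is attached by directed ortho-metalation. Both C4a and C8 are ortho to O8a, so C8 is first blocked: in the bis(methoxymethyl) ether 18 the hydrogen between the two acetal oxygens (C8) is lithiated and silylated (20). The only remaining ring hydrogen (C4a) is then lithiated and acylated (22). Acid removes the acetals and the silicon block together (23), and hydrogen bonding of O8a–H to the new carbonyl allows selective allylation of O7 (24). The silyl ether of 16 is removed first (17). A shorter plan that keeps it and later distinguishes two aryl silyl ethers was not adopted, because nothing in the structure makes such a cleavage selective.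

**16 to 7 and 12 (C4a–C5, C7–C8, C8a–C4a, C6–C7).** Ring A is taken apart into the diazoketone 7 and the siloxyalkyne 12. Forward, 7 gives vinylketene 13, which combines with 12 through 14 and 15 to the phenol. The gain is that O5 and O6 are methylated in an acyclic precursor, O7 and O8a arrive unmethylated, and C8 carries hydrogen.

**7 back to 1 and 2; 12 back to 8 and 9.** The diazoketone is an acylated diazoalkane from acid 5, obtained from ester 4, itself the O-methylated formylation product of 1 with 2. The alkyne is the O-silylated ynolate of 8, silylated with 9.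

## Alternatives that were turned down

**Alternative 1:** The side-chain stereocentre is made last, by cutting the two C–O bonds of an oxirane. The (E)-allylic alcohol A2, a hydroxyprenyl flavonol protected at O3 and O7, would be epoxidised by the Sharpless titanium–tartrate catalyst (Ti(OiPr)4 with the D-(−)-tartrate diester and an alkyl hydroperoxide) to the (2R,3R)-epoxy alcohol A1. Its oxirane CH carbon already has the configuration of the target carbinol. Conversion of the primary hydroxyl into an iodide and zinc-induced reductive opening would then reveal the 2-hydroxy-3-methylbut-3-enyl unit.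
- For it: epoxidation of a trisubstituted (E)-allylic alcohol is among the most dependable enantioselective reactions and its facial sense is predictable. On this point it is stronger than the reduction of 29, whose two ketone substituents differ less.
- Against it: A2 needs an (E)-selective hydroxyprenyl installation; the epoxidation runs on the complete, Lewis-basic chromenone; and activation, reductive opening and two deprotections follow at the end of the longest sequence. It also leaves the construction of ring A open.
- Comparison: the chosen route sets the carbinol early on a small bromoarene and spends its key step on the ring A pattern.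

**Alternative 2:** Ring C is cut at C3–C4. SmI2 would couple the two aldehydes of A4 (the aryl aldehyde on C4a and the tethered alpha-aryloxy aldehyde) to the flavan-3,4-diol A3.
- For it: ketyl–aldehyde cyclisations to six-membered diols are reliable, O3 and O4 arrive together, and no chalcone is involved, so aurone formation is excluded. In that respect it is stronger than step 17.
- Against it: the alpha carbon of one aldehyde in A4 bears both an aryloxy group and an aryl ring. Such aldehydes enolise, and under single-electron reduction alpha-aryloxy carbonyl compounds tend to lose aryloxide, which would cut the tether before the C–C bond forms. A3 lies two oxidations below the flavonol, and its three new stereocentres are destroyed by oxidants that must spare the alkene, the benzylic CH2 and two electron-rich arenes.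
- Comparison: it is several steps longer than aldol plus oxidative cyclisation from 24 and 32, and it also presupposes a fully substituted ring A aldehyde.

**Alternative 3:** C4a–C4, C4–C3 and O1–C2 are cut at once. The ortho-iodophenol A6, carbon monoxide A8 and the aryl alkyne A7 would be joined by PdCl2(PPh3)2 and an amine (carbonylative alkynylation, then 6-endo oxa-Michael closure) to the flavone A5.
- For it: it is highly convergent and builds ring C in one step without aurone-prone intermediates. In convergence it is at least equal to the aldol union.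
- Against it: A5 lacks the 3-hydroxyl. Adding it needs either an electrophilic epoxidising agent, which would also attack the isopropenyl group, or C3-lithiation, borylation and oxidation with strong base in the presence of two silyl ethers. A6 needs iodination at C4a and not C8, the same regiochemical problem, and its iodine sits between two ortho substituents. A7 costs an extra homologation.
- Comparison: the step count is about equal (coupling plus hydroxylation against aldol plus oxidative cyclisation). The chosen route obtains the 3-hydroxyl from the ring-forming step itself and needs no late strong base.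

Key step: step 5

Remark on the chemistry: the enol ether double bond of 3–7 and 13–15 is written with the Z geometry expected from O-methylation; either geometry would serve, because both carbons become aromatic in step 5.

## Route

Step 1
Reactants: 1 methyl methoxyacetate; 2 methyl formate
Product: 4 methyl (Z)-2,3-dimethoxyprop-2-enoate, via sodium enolate 3 (not isolated)
Conditions: NaH, THF, 0 °C → rt; then Me2SO4, DMF, rt
Reagents that add atoms: dimethyl sulfate, COS(=O)(=O)OC
Why: Crossed Claisen condensation with the non-enolisable formate gives the sodium enolate of the formyl ester, which the hard electrophile dimethyl sulfate should methylate on oxygen in a dipolar solvent (enol ether formation).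

Step 2
Reactants: 4 methyl (Z)-2,3-dimethoxyprop-2-enoate
Product: 5 (Z)-2,3-dimethoxyprop-2-enoic acid
Conditions: LiOH·H2O, THF/H2O, rt; then 1 M HCl to pH 3, 0 °C
Reagents that add atoms: lithium hydroxide, [Li+].[OH-]
Why: Ester saponification by acyl substitution; the push-pull enol ether is stable to hydroxide and should survive a brief cold acidification.

Step 3
Reactants: 5 (Z)-2,3-dimethoxyprop-2-enoic acid
Product: 7 (Z)-1-diazo-3,4-dimethoxybut-3-en-2-one, via acid chloride 6 (not isolated)
Conditions: (COCl)2, DMF (cat.), CH2Cl2, 0 °C → rt, evaporate; then CH2N2 (3 equiv), Et2O, 0 °C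
Reagents that add atoms: diazomethane, C=[N+]=[N-]
Why: Acylation of diazomethane by the acid chloride (first stage of the Arndt–Eistert sequence), with excess diazomethane taking up HCl; the acid chloride has no alpha hydrogen, so no ketene can form, and the donor-substituted double bond is a poor dipolarophile.

Step 4
Reactants: 8 acetylene; 9 triisopropylsilyl chloride
Product: 12 (triisopropylsiloxy)ethyne, via lithium acetylide 10 (not isolated), via lithium ethynolate 11 (not isolated)
Conditions: n-BuLi, THF, −78 °C; t-BuOOLi (from t-BuOOH and LiN(SiMe3)2), −78 → 0 °C; then 9, −78 → 0 °C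
Reagents that add atoms: tert-butyl hydroperoxide, CC(C)(C)OO
Why: The acetylide attacks the electrophilic oxygen of lithium tert-butyl peroxide to give the ynolate (known oxidation of lithium acetylides), and the bulky silyl chloride should silylate the ynolate on oxygen, giving the kinetically stable triisopropylsilyl ynol ether and not a silylketene.

Step 5
Reactants: 7 (Z)-1-diazo-3,4-dimethoxybut-3-en-2-one; 12 (triisopropylsiloxy)ethyne
Product: 16 2,3-dimethoxy-5-(triisopropylsilyloxy)phenol, via vinylketene 13 (not isolated), via cyclobutenone 14 (not isolated), via dienylketene 15 (not isolated)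
Conditions: hν (254 nm, Vycor), ClCH2CH2Cl (degassed), 12 (2 equiv), rt; then 80 °C
Reagents that add atoms: none
Why: Irradiation of 7 expels N2 and the alkenyl group migrates to the carbene carbon (photochemical Wolff rearrangement, forming C4a–C5) to give vinylketene 13. The terminal carbon of 12, made nucleophilic by the silyloxy oxygen, attacks the electrophilic ketene carbonyl carbon, and the (2+2) cycloaddition gives cyclobutenone 14, forming C7–C8 and C8a–C4a. Under the irradiation or on warming, 14 opens by reversible 4-electron electrocyclic cleavage to dienylketene 15. Ring A then closes by thermally allowed, disrotatory 6-electron electrocyclisation of 15 (six-membered closure between the ketene carbon and the methoxy-bearing terminus, forming C6–C7), and the cyclohexadienone tautomerises to the phenol. The closest known reaction type is the Danheiser benzannulation in its photochemical Wolff variant with 1-siloxyalkynes, which gives resorcinol monosilyl ethers. No stereocentre is formed, and the enol ether geometry of 7 is irrelevant because both carbons become aromatic. The selectivity needed is the orientation of the (2+2) step, which the polarisation of the ynol ether secures: the silyloxy carbon ends meta to the new hydroxyl with C8–H between them, and the methyl ethers stay on C5 and C6. Excess 12 and the final period at 80 °C should suppress trapping of 13 by the product phenol and drive residual 14 to 16.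

Step 6
Reactants: 16 2,3-dimethoxy-5-(triisopropylsilyloxy)phenol
Product: 17 4,5-dimethoxybenzene-1,3-diol
Conditions: Bu4NF, THF, 0 °C; aq. NH4Cl
Reagents that add atoms: none
Why: Fluoride cleaves the aryl silyl ether (strong Si–F bond); the silyl group was needed to make the alkyne a stable, polarised ketene partner, and both resorcinol oxygens must now carry identical, strongly directing acetal groups.

Step 7
Reactants: 17 4,5-dimethoxybenzene-1,3-diol
Product: 18 1,2-dimethoxy-3,5-bis(methoxymethoxy)benzene
Conditions: NaH, MeOCH2Cl, DMF, 0 °C → rt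
Reagents that add atoms: chloromethyl methyl ether, COCCl
Why: Williamson alkylation of both phenoxides; the methoxymethyl ethers direct the two lithiations and later leave under acid that the methyl ethers withstand.

Step 8
Reactants: 18 1,2-dimethoxy-3,5-bis(methoxymethoxy)benzene
Product: 20 [3,4-dimethoxy-2,6-bis(methoxymethoxy)phenyl]trimethylsilane, via C8 aryllithium 19 (not isolated)
Conditions: n-BuLi, THF, 0 °C; then Me3SiCl, −78 °C → rt
Reagents that add atoms: chlorotrimethylsilane, C[Si](C)(C)Cl
Why: Directed ortho-metalation should occur at C8, the hydrogen flanked by two chelating acetal oxygens, in preference to C4a, which has only one such neighbour; silylation makes C8 a blocked position that is unmasked later by protodesilylation.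

Step 9
Reactants: 20 [3,4-dimethoxy-2,6-bis(methoxymethoxy)phenyl]trimethylsilane
Product: 22 1-[2,3-dimethoxy-4,6-bis(methoxymethoxy)-5-(trimethylsilyl)phenyl]ethan-1-one, via C4a aryllithium 21 (not isolated)
Conditions: s-BuLi, TMEDA, THF, −78 °C; then MeC(O)N(OMe)Me, −78 → 0 °C
Reagents that add atoms: N-methoxy-N-methylacetamide, CC(=O)N(C)OC
Why: The only remaining ring hydrogen (C4a) lies between a methoxymethoxy and a methoxy group, so the second directed ortho-metalation is unambiguous; the Weinreb amide acylates the aryllithium through a chelated tetrahedral intermediate that prevents over-addition.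

Step 10
Reactants: 22 1-[2,3-dimethoxy-4,6-bis(methoxymethoxy)-5-(trimethylsilyl)phenyl]ethan-1-one
Product: 23 1-(2,4-dihydroxy-5,6-dimethoxyphenyl)ethan-1-one
Conditions: 3 M HCl, MeOH, 55 °C
Reagents that add atoms: none
Why: Acid-catalysed acetal exchange removes both methoxymethyl groups (formaldehyde is trapped by methanol), and ipso-protonation at C8, ortho to both freed hydroxyls and para to the C5 methoxy group, expels the silyl group (protodesilylation); the aryl methyl ethers are inert.

Step 11
Reactants: 23 1-(2,4-dihydroxy-5,6-dimethoxyphenyl)ethan-1-one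
Product: 24 1-[2-hydroxy-5,6-dimethoxy-4-(prop-2-en-1-yloxy)phenyl]ethan-1-one
Conditions: allyl bromide (1.05 equiv), K2CO3, acetone, 50 °C
Reagents that add atoms: allyl bromide, C=CCBr
Why: Williamson etherification should be selective for the hydroxyl para to the acetyl group (future O7), which is the more acidic and is not held in the hydrogen bond that deactivates the ortho hydroxyl (future O8a).

Step 12
Reactants: 25 2-(5-bromo-2-methoxyphenyl)acetic acid
Product: 27 2-(5-bromo-2-methoxyphenyl)-N-methoxy-N-methylacetamide, via acyl imidazole 26 (not isolated)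
Conditions: 1,1'-carbonyldiimidazole, CH2Cl2, rt; then MeNHOMe·HCl, rt
Reagents that add atoms: N,O-dimethylhydroxylamine hydrochloride, CNOC.Cl
Why: Carboxyl activation as the acyl imidazole and amide formation (Weinreb amide synthesis); the aryl bromide is untouched.

Step 13
Reactants: 27 2-(5-bromo-2-methoxyphenyl)-N-methoxy-N-methylacetamide; 28 isopropenylmagnesium bromide
Product: 29 1-(5-bromo-2-methoxyphenyl)-3-methylbut-3-en-2-one
Conditions: THF, −20 → 0 °C; inverse quench into cold 1 M HCl
Reagents that add atoms: none
Why: Grignard addition to the Weinreb amide stops at the chelated tetrahedral adduct, which collapses to the enone only on work-up; the acidic quench protonates the liberated hydroxylamine so that it cannot add to the enone.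

Step 14
Reactants: 29 1-(5-bromo-2-methoxyphenyl)-3-methylbut-3-en-2-one
Product: 30 (2R)-1-(5-bromo-2-methoxyphenyl)-3-methylbut-3-en-2-ol
Conditions: (S)-1-methyl-3,3-diphenyltetrahydro-1H,3H-pyrrolo[1,2-c][1,3,2]oxazaborole (20 mol%), catecholborane, toluene, −78 °C
Reagents that add atoms: none
Why: Corey–Bakshi–Shibata reduction: the ketone binds the ring boron anti to its larger group, here the alpha-branched alkenyl group, and hydride is delivered from the nitrogen-bound borane to one face, which with the (S)-catalyst should give the (R)-carbinol; catecholborane at low temperature avoids hydroboration of the alkene.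

Step 15
Reactants: 30 (2R)-1-(5-bromo-2-methoxyphenyl)-3-methylbut-3-en-2-ol
Product: 32 3-[(2R)-2-hydroxy-3-methylbut-3-en-1-yl]-4-methoxybenzaldehyde, via dilithio species 31 (not isolated)
Conditions: n-BuLi (2.2 equiv), THF, −78 °C; then DMF, −78 → 0 °C; aq. NH4Cl
Reagents that add atoms: N,N-dimethylformamide, CN(C)C=O
Why: The first equivalent forms the lithium alkoxide, the second effects bromine–lithium exchange, and DMF formylates the aryllithium (Bouveault formylation); the carbinol carbon is not acidic, so the stereocentre is untouched.

Step 16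
Reactants: 24 1-[2-hydroxy-5,6-dimethoxy-4-(prop-2-en-1-yloxy)phenyl]ethan-1-one; 32 3-[(2R)-2-hydroxy-3-methylbut-3-en-1-yl]-4-methoxybenzaldehyde
Product: 33 (2E)-1-[2-hydroxy-5,6-dimethoxy-4-(prop-2-en-1-yloxy)phenyl]-3-{3-[(2R)-2-hydroxy-3-methylbut-3-en-1-yl]-4-methoxyphenyl}prop-2-en-1-one
Conditions: KOH, EtOH/H2O, rt
Reagents that add atoms: none
Why: Claisen–Schmidt condensation of the methyl ketone enolate with the non-enolisable aldehyde, followed by E1cB dehydration, gives the (E)-enone; the allyl ether, the secondary alcohol and the alkene are stable to hydroxide.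

Step 17
Reactants: 33 (2E)-1-[2-hydroxy-5,6-dimethoxy-4-(prop-2-en-1-yloxy)phenyl]-3-{3-[(2R)-2-hydroxy-3-methylbut-3-en-1-yl]-4-methoxyphenyl}prop-2-en-1-one
Product: 34 3-hydroxy-2-{3-[(2R)-2-hydroxy-3-methylbut-3-en-1-yl]-4-methoxyphenyl}-5,6-dimethoxy-7-(prop-2-en-1-yloxy)-4H-chromen-4-one
Conditions: 30% H2O2, NaOH, MeOH, 0 °C → rt
Reagents that add atoms: hydrogen peroxide, OO
Why: Algar–Flynn–Oyamada reaction: the phenoxide adds to C2 of the enone (six-membered closure), peroxide hydroxylates C3, and a further oxidation establishes the C2–C3 double bond; alkaline peroxide does not epoxidise the unactivated isopropenyl and allyl double bonds.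

Step 18
Reactants: 34 3-hydroxy-2-{3-[(2R)-2-hydroxy-3-methylbut-3-en-1-yl]-4-methoxyphenyl}-5,6-dimethoxy-7-(prop-2-en-1-yloxy)-4H-chromen-4-one
Product: 35 3,7-dihydroxy-2-{3-[(2R)-2-hydroxy-3-methylbut-3-en-1-yl]-4-methoxyphenyl}-5,6-dimethoxy-4H-chromen-4-one (CNP0264719.1)
Conditions: Pd(PPh3)4 (5 mol%), morpholine, THF, rt
Reagents that add atoms: none
Why: Zerovalent palladium ionises the aryl allyl ether to a pi-allyl complex and the phenoxide, and morpholine captures the allyl group irreversibly (Tsuji–Trost deallylation); the free allylic alcohol of the side chain is not ionised under these neutral conditions, so the stereocentre and the isopropenyl group should be untouched.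

## Compound list

1 | methyl methoxyacetate | COCC(=O)OC | starting material
2 | methyl formate | COC=O | starting material
3 | sodium (Z)-2,3-dimethoxy-3-oxoprop-1-en-1-olate | [Na+].[O-]/C=C(\OC)C(=O)OC | intermediate
4 | methyl (Z)-2,3-dimethoxyprop-2-enoate | CO/C=C(\OC)C(=O)OC | intermediate
5 | (Z)-2,3-dimethoxyprop-2-enoic acid | CO/C=C(\OC)C(=O)O | intermediate
6 | (Z)-2,3-dimethoxyprop-2-enoyl chloride | CO/C=C(\OC)C(=O)Cl | intermediate
7 | (Z)-1-diazo-3,4-dimethoxybut-3-en-2-one | CO/C=C(\OC)C(=O)C=[N+]=[N-] | intermediate
8 | acetylene | C#C | starting material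
9 | triisopropylsilyl chloride | CC(C)[Si](Cl)(C(C)C)C(C)C | starting material
10 | lithium acetylide | [Li]C#C | intermediate
11 | lithium ethynolate | [Li+].[O-]C#C | intermediate
12 | (triisopropylsiloxy)ethyne | C#CO[Si](C(C)C)(C(C)C)C(C)C | intermediate
13 | (3Z)-3,4-dimethoxybuta-1,3-dien-1-one (vinylketene) | CO/C=C(\OC)C=C=O | intermediate
14 | 4-[(Z)-1,2-dimethoxyethenyl]-3-(triisopropylsilyloxy)cyclobut-2-en-1-one | CO/C=C(\OC)C1C(=O)C=C1O[Si](C(C)C)(C(C)C)C(C)C | intermediate
15 | (3E,5Z)-5,6-dimethoxy-3-(triisopropylsilyloxy)hexa-1,3,5-trien-1-one (dienylketene) | O=C=C/C(O[Si](C(C)C)(C(C)C)C(C)C)=C\C(OC)=C\OC | intermediate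
16 | 2,3-dimethoxy-5-(triisopropylsilyloxy)phenol | COc1c(O)cc(O[Si](C(C)C)(C(C)C)C(C)C)cc1OC | intermediate
17 | 4,5-dimethoxybenzene-1,3-diol | COc1cc(O)cc(O)c1OC | intermediate
18 | 1,2-dimethoxy-3,5-bis(methoxymethoxy)benzene | COCOc1cc(OCOC)c(OC)c(OC)c1 | intermediate
19 | [3,4-dimethoxy-2,6-bis(methoxymethoxy)phenyl]lithium | [Li]c1c(OCOC)cc(OC)c(OC)c1OCOC | intermediate
20 | [3,4-dimethoxy-2,6-bis(methoxymethoxy)phenyl]trimethylsilane | C[Si](C)(C)c1c(OCOC)cc(OC)c(OC)c1OCOC | intermediate
21 | [2,3-dimethoxy-4,6-bis(methoxymethoxy)-5-(trimethylsilyl)phenyl]lithium | [Li]c1c(OC)c(OC)c(OCOC)c([Si](C)(C)C)c1OCOC | intermediate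
22 | 1-[2,3-dimethoxy-4,6-bis(methoxymethoxy)-5-(trimethylsilyl)phenyl]ethan-1-one | CC(=O)c1c(OC)c(OC)c(OCOC)c([Si](C)(C)C)c1OCOC | intermediate
23 | 1-(2,4-dihydroxy-5,6-dimethoxyphenyl)ethan-1-one | CC(=O)c1c(O)cc(O)c(OC)c1OC | intermediate
24 | 1-[2-hydroxy-5,6-dimethoxy-4-(prop-2-en-1-yloxy)phenyl]ethan-1-one | CC(=O)c1c(O)cc(OCC=C)c(OC)c1OC | intermediate
25 | 2-(5-bromo-2-methoxyphenyl)acetic acid | COc1ccc(Br)cc1CC(=O)O | starting material
26 | 2-(5-bromo-2-methoxyphenyl)-1-(1H-imidazol-1-yl)ethan-1-one | COc1ccc(Br)cc1CC(=O)n1ccnc1 | intermediate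
27 | 2-(5-bromo-2-methoxyphenyl)-N-methoxy-N-methylacetamide | COc1ccc(Br)cc1CC(=O)N(C)OC | intermediate
28 | isopropenylmagnesium bromide | C=C(C)[Mg]Br | starting material
29 | 1-(5-bromo-2-methoxyphenyl)-3-methylbut-3-en-2-one | C=C(C)C(=O)Cc1cc(Br)ccc1OC | intermediate
30 | (2R)-1-(5-bromo-2-methoxyphenyl)-3-methylbut-3-en-2-ol | C=C(C)[C@H](O)Cc1cc(Br)ccc1OC | intermediate
31 | lithium (2R)-1-(5-lithio-2-methoxyphenyl)-3-methylbut-3-en-2-olate | C=C(C)[C@H](O[Li])Cc1cc([Li])ccc1OC | intermediate
32 | 3-[(2R)-2-hydroxy-3-methylbut-3-en-1-yl]-4-methoxybenzaldehyde | C=C(C)[C@H](O)Cc1cc(C=O)ccc1OC | intermediate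
33 | (2E)-1-[2-hydroxy-5,6-dimethoxy-4-(prop-2-en-1-yloxy)phenyl]-3-{3-[(2R)-2-hydroxy-3-methylbut-3-en-1-yl]-4-methoxyphenyl}prop-2-en-1-one | C=C(C)[C@H](O)Cc1cc(/C=C/C(=O)c2c(O)cc(OCC=C)c(OC)c2OC)ccc1OC | intermediate
34 | 3-hydroxy-2-{3-[(2R)-2-hydroxy-3-methylbut-3-en-1-yl]-4-methoxyphenyl}-5,6-dimethoxy-7-(prop-2-en-1-yloxy)-4H-chromen-4-one | C=C(C)[C@H](O)Cc1cc(-c2oc3cc(OCC=C)c(OC)c(OC)c3c(=O)c2O)ccc1OC | intermediate
35 | 3,7-dihydroxy-2-{3-[(2R)-2-hydroxy-3-methylbut-3-en-1-yl]-4-methoxyphenyl}-5,6-dimethoxy-4H-chromen-4-one | C=C(C)[C@H](O)Cc1cc(-c2oc3cc(O)c(OC)c(OC)c3c(=O)c2O)ccc1OC | target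

## Step count and least certain steps

Total step count: 18. Longest linear sequence: 13 steps (steps 1, 2, 3, 5, 6, 7, 8, 9, 10, 11, 16, 17, 18).

**Step 5 (key step).** The most likely failure is interception of vinylketene 13 before it meets the alkyne: addition of the product phenol or of traces of water to the ketene, ketene dimerisation, or photodegradation of the electron-rich enol ether, because all of the ketene is generated under irradiation. The fallback generates the same vinylketene thermally and in low stationary concentration. Commercial methyl 4-methoxy-3-oxobutanoate would be converted with trimethyl orthoformate and catalytic H2SO4 into methyl (2E)-3,4-dimethoxybut-2-enoate F1, saponified (LiOH) to (2E)-3,4-dimethoxybut-2-enoic acid F2, and turned with oxalyl chloride into (2E)-3,4-dimethoxybut-2-enoyl chloride F3. Slow addition of Et3N to F3 and 12 in toluene at 80 °C should cause 1,4-dehydrochlorination to 13, which enters the same cycloaddition, ring opening and ring closure. This fallback sets out from 12 and comes back to the route at 16.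

**Step 4.** The lithium acetylide may disproportionate while the oxygen transfer is warmed, and the unhindered ynolate may be silylated on carbon or the terminal ynol ether may undergo a 1,3-silyl shift to a silylketene. The fallback carries a silicon substituent on the alkyne terminus. Trimethylsilylacetylene and 9 under the same protocol should give 1-(triisopropylsiloxy)-2-(trimethylsilyl)ethyne F4, a shielded siloxyalkyne. Irradiation with 7 as in step 5 should give 2,3-dimethoxy-5-(triisopropylsilyloxy)-6-(trimethylsilyl)phenol F5, in which the silyl group sits on C8. Bu4NF would cleave only the O–Si bond to give 4,5-dimethoxy-2-(trimethylsilyl)benzene-1,3-diol F6, and NaH with chloromethyl methyl ether gives 20. This fallback sets out from 7 and comes back at 20, so steps 6 to 8 fall away.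

**Step 3.** Diazomethane may add as a 1,3-dipole to the conjugated double bond, or the enol ether may be lost to HCl during acid chloride formation. The fallback avoids the acid chloride. Ester 4 would be converted with MeNHOMe·HCl and i-PrMgCl into (Z)-N,2,3-trimethoxy-N-methylprop-2-enamide F7, and MeMgBr gives (Z)-3,4-dimethoxybut-3-en-2-one F8. Its lithium enolate (LiN(SiMe3)2) would be trifluoroacetylated with 2,2,2-trifluoroethyl trifluoroacetate to (Z)-1,1,1-trifluoro-5,6-dimethoxyhex-5-ene-2,4-dione F9 (not isolated). Methanesulfonyl azide, Et3N and water in MeCN then give 7 by detrifluoroacetylative diazo transfer. This fallback sets out from 4 and comes back at 7.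

**Step 14.** Facial discrimination may be poor if the arylmethyl group competes with the isopropenyl group as the larger substituent, and hydroboration or conjugate reduction may intrude. The fallback separates reduction from stereocontrol. Luche reduction (NaBH4, CeCl3) of 29 gives racemic 1-(5-bromo-2-methoxyphenyl)-3-methylbut-3-en-2-ol F10. Sharpless kinetic resolution (Ti(OiPr)4, L-(+)-diisopropyl tartrate, t-BuOOH, CH2Cl2, −20 °C) should epoxidise the (S)-enantiomer to (1S)-2-(5-bromo-2-methoxyphenyl)-1-[(2R)-2-methyloxiran-2-yl]ethan-1-ol F11 and leave the (R)-alcohol. This fallback sets out from 29 and comes back at 30.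

**Step 17.** Five-membered ring closure by attack on the alpha carbon of the epoxidised chalcone would lead to aurone-type products, a path favoured by the C5 methoxy group ortho to the carbonyl. The fallback separates epoxidation from ring closure. Ketone 24 would be protected (NaH, chloromethyl methyl ether) as 1-[5,6-dimethoxy-2-(methoxymethoxy)-4-(prop-2-en-1-yloxy)phenyl]ethan-1-one F12 and condensed with 32 (KOH, EtOH) to the 2'-protected chalcone F13. Alkaline H2O2 (Weitz–Scheffer epoxidation) gives the trans-epoxy ketone F14 as two diastereomers. Dilute HCl in MeOH removes the acetal, and the phenol opens the oxirane at the benzylic carbon (6-endo) to the trans-3-hydroxyflavanone F15. Alkaline H2O2 then dehydrogenates F15 to 34. This fallback sets out from 24 (with 32) and comes back at 34.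

## Further compounds

F1 | step 5 | methyl (2E)-3,4-dimethoxybut-2-enoate | COC/C(OC)=C\C(=O)OC
F2 | step 5 | (2E)-3,4-dimethoxybut-2-enoic acid | COC/C(OC)=C\C(=O)O
F3 | step 5 | (2E)-3,4-dimethoxybut-2-enoyl chloride | COC/C(OC)=C\C(=O)Cl
F4 | step 4 | 1-(triisopropylsiloxy)-2-(trimethylsilyl)ethyne | C[Si](C)(C)C#CO[Si](C(C)C)(C(C)C)C(C)C
F5 | step 4 | 2,3-dimethoxy-5-(triisopropylsilyloxy)-6-(trimethylsilyl)phenol | COc1cc(O[Si](C(C)C)(C(C)C)C(C)C)c([Si](C)(C)C)c(O)c1OC
F6 | step 4 | 4,5-dimethoxy-2-(trimethylsilyl)benzene-1,3-diol | COc1cc(O)c([Si](C)(C)C)c(O)c1OC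
F7 | step 3 | (Z)-N,2,3-trimethoxy-N-methylprop-2-enamide | CO/C=C(\OC)C(=O)N(C)OC
F8 | step 3 | (Z)-3,4-dimethoxybut-3-en-2-one | CO/C=C(\OC)C(C)=O
F9 | step 3 | (Z)-1,1,1-trifluoro-5,6-dimethoxyhex-5-ene-2,4-dione | CO/C=C(\OC)C(=O)CC(=O)C(F)(F)F
F10 | step 14 | racemic 1-(5-bromo-2-methoxyphenyl)-3-methylbut-3-en-2-ol | C=C(C)C(O)Cc1cc(Br)ccc1OC
F11 | step 14 | (1S)-2-(5-bromo-2-methoxyphenyl)-1-[(2R)-2-methyloxiran-2-yl]ethan-1-ol | C[C@@]1(CO1)[C@@H](O)Cc1cc(Br)ccc1OC
F12 | step 17 | 1-[5,6-dimethoxy-2-(methoxymethoxy)-4-(prop-2-en-1-yloxy)phenyl]ethan-1-one | CC(=O)c1c(OCOC)cc(OCC=C)c(OC)c1OC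
F13 | step 17 | (2E)-1-[5,6-dimethoxy-2-(methoxymethoxy)-4-(prop-2-en-1-yloxy)phenyl]-3-{3-[(2R)-2-hydroxy-3-methylbut-3-en-1-yl]-4-methoxyphenyl}prop-2-en-1-one | C=C(C)[C@H](O)Cc1cc(/C=C/C(=O)c2c(OCOC)cc(OCC=C)c(OC)c2OC)ccc1OC
F14 | step 17 | trans-epoxy ketone of F13 (two diastereomers; oxirane carbons not specified) | C=C(C)[C@H](O)Cc1cc(C2OC2C(=O)c2c(OCOC)cc(OCC=C)c(OC)c2OC)ccc1OC
F15 | step 17 | trans-3-hydroxy-2-{3-[(2R)-2-hydroxy-3-methylbut-3-en-1-yl]-4-methoxyphenyl}-5,6-dimethoxy-7-(prop-2-en-1-yloxy)chroman-4-one (two diastereomers; C2 and C3 not specified) | C=C(C)[C@H](O)Cc1cc(C2Oc3cc(OCC=C)c(OC)c(OC)c3C(=O)C2O)ccc1OC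
A1 | alternative 1 | {(2R,3R)-3-[2-methoxy-5-(5,6-dimethoxy-3-(methoxymethoxy)-4-oxo-7-(triisopropylsilyloxy)-4H-chromen-2-yl)benzyl]-2-methyloxiran-2-yl}methanol | OC[C@]1(C)[C@H](O1)Cc1cc(-c2oc3cc(O[Si](C(C)C)(C(C)C)C(C)C)c(OC)c(OC)c3c(=O)c2OCOC)ccc1OC
A2 | alternative 1 | 2-{3-[(2E)-4-hydroxy-3-methylbut-2-en-1-yl]-4-methoxyphenyl}-5,6-dimethoxy-3-(methoxymethoxy)-7-(triisopropylsilyloxy)-4H-chromen-4-one | OC/C(C)=C/Cc1cc(-c2oc3cc(O[Si](C(C)C)(C(C)C)C(C)C)c(OC)c(OC)c3c(=O)c2OCOC)ccc1OC
A3 | alternative 2 | 2-{3-[(2R)-2-(tert-butyldimethylsilyloxy)-3-methylbut-3-en-1-yl]-4-methoxyphenyl}-5,6-dimethoxy-7-(triisopropylsilyloxy)chromane-3,4-diol (mixture at C2, C3 and C4) | C=C(C)[C@H](O[Si](C)(C)C(C)(C)C)Cc1cc(C2Oc3cc(O[Si](C(C)C)(C(C)C)C(C)C)c(OC)c(OC)c3C(O)C2O)ccc1OC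
A4 | alternative 2 | 6-{1-[3-((2R)-2-(tert-butyldimethylsilyloxy)-3-methylbut-3-en-1-yl)-4-methoxyphenyl]-2-oxoethoxy}-2,3-dimethoxy-4-(triisopropylsilyloxy)benzaldehyde | C=C(C)[C@H](O[Si](C)(C)C(C)(C)C)Cc1cc(C(C=O)Oc2cc(O[Si](C(C)C)(C(C)C)C(C)C)c(OC)c(OC)c2C=O)ccc1OC
A5 | alternative 3 | 2-{3-[(2R)-2-(tert-butyldimethylsilyloxy)-3-methylbut-3-en-1-yl]-4-methoxyphenyl}-5,6-dimethoxy-7-(triisopropylsilyloxy)-4H-chromen-4-one | C=C(C)[C@H](O[Si](C)(C)C(C)(C)C)Cc1cc(-c2cc(=O)c3c(OC)c(OC)c(O[Si](C(C)C)(C(C)C)C(C)C)cc3o2)ccc1OC
A6 | alternative 3 | 2-iodo-3,4-dimethoxy-5-(triisopropylsilyloxy)phenol | Oc1cc(O[Si](C(C)C)(C(C)C)C(C)C)c(OC)c(OC)c1I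
A7 | alternative 3 | tert-butyl{[(2R)-1-(5-ethynyl-2-methoxyphenyl)-3-methylbut-3-en-2-yl]oxy}dimethylsilane | C=C(C)[C@H](O[Si](C)(C)C(C)(C)C)Cc1cc(C#C)ccc1OC
A8 | alternative 3 | carbon monoxide | [C-]#[O+]
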